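**Plan**

1. Numbering used in the text (not the locants of the systematic names): C1 CH–O-tiglate, C2 CH2, C3 CH–O-senecioate, C4 CMe2, cyclobutane C5–C6–C11–C10 with C11 the quaternary methyl carbon, C7 C=O, C8=C9(Me); the seven-membered ring is C11–C1–C2–C3–C4–C5 closed through C6.
2. Cuts: the two ester C–O bonds (with C3–H); the C7 carbonyl and the C8=C9 position (back to exocyclic C9=CH2 and a C7 methylene); a hydroxyl is put back on C5 and C4–C5 is cut as an aldol bond; C5–C6 and C10–C11 are cut as a ketene–alkene cycloadduct; C1–C2 is cut as an aldol bond, leaving a geranic acid chain oxidised at its (E)-methyl group.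
3. Enabling feature: C4, α to the C3 oxygen function, is bonded to cyclobutane carbon C5, so C3(=O)–C4–C5(OH) is an aldol retron; as a cyclobutanone carbonyl, C5 is strain-activated, cannot enolise (C6 and C10 are bridgeheads) and sits 1,3 across the four-membered ring from C11, which holds the C1–C4 chain on the same face.
4. Forward: chain from geranic acid, C1–C2 aldol, ketene [2+2] (four- and six-membered rings in one step), Mukaiyama aldol closing the seven-membered ring, then alkene shift, removal of the C5 oxygen, C7 oxidation and the two esters.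
5. Stereochemistry: C1 from a catalytic enantioselective aldol addition; C6, C10, C11 from the suprafacial ketene addition to the (E)-alkene on the face chosen by C1; C5 from the tether (ring closure) and the cage (hydrogen transfer); C3 from hydride delivery by the C1 oxygen (1,3-anti).

Key step: step 9

Remark: in step 4 the (R,R)-bisphosphoramide is assumed to expose the Re face of the enal, as it does for aryl- and alkenyl-substituted aldehydes; if the enal responds in the opposite sense, the (S,S)-catalyst is used instead.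

**Route**

Step 1
Reactants: 1 geranic acid [(2E)-3,7-dimethylocta-2,6-dienoic acid]
Product: 2 prop-2-en-1-yl (2E)-3,7-dimethylocta-2,6-dienoate (allyl geranate)
Conditions: allyl bromide, K2CO3, DMF, rt
Reagents that add atoms: allyl bromide, C=CCBr
Why: Carboxylate O-alkylation (SN2) gives the allyl ester, chosen because zerovalent palladium can later remove it under neutral conditions that spare the vinyl ketone and the β-silyloxy ketone.

Step 2
Reactants: 2 allyl geranate
Product: 4 prop-2-en-1-yl (2E,6E)-3,7-dimethyl-8-oxoocta-2,6-dienoate, via allylic alcohol 3 (not isolated)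
Conditions: SeO2 (cat.), tBuOOH, salicylic acid (cat.), CH2Cl2, rt; filter; MnO2, CH2Cl2, rt
Reagents that add atoms: selenium dioxide, O=[Se]=O (oxygen carrier); tert-butyl hydroperoxide, CC(C)(C)OO (terminal oxygen source)
Why: Selenium dioxide allylic oxidation (ene reaction followed by 2,3-sigmatropic shift) selects the (E)-methyl group of the electron-rich trisubstituted alkene over the conjugated ester and the allyl group, and MnO2 then oxidises the allylic alcohol so that alcohol and aldehyde converge on the single (E)-enal.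

Step 3
Reactants: 5 3-methylbut-3-en-2-one
Product: 6 3-methyl-2-(trimethylsilyloxy)buta-1,3-diene
Conditions: LiN(iPr)2, THF, −78 °C; Me3SiCl
Reagents that add atoms: chlorotrimethylsilane, C[Si](C)(C)Cl
Why: Kinetic enolisation at the α′-methyl group with a hindered amide base and O-silylation (kinetic silyl enol ether formation) should give the cross-conjugated 2-silyloxydiene without touching the vinylic methyl group.

Step 4
Reactants: 4 prop-2-en-1-yl (2E,6E)-3,7-dimethyl-8-oxoocta-2,6-dienoate; 6 3-methyl-2-(trimethylsilyloxy)buta-1,3-diene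
Product: 7 prop-2-en-1-yl (2E,6E,8R)-8-hydroxy-3,7,11-trimethyl-10-oxododeca-2,6,11-trienoate
Conditions: SiCl4, (R,R)-bisphosphoramide (from N,N′-dimethyl-1,1′-binaphthyl-2,2′-diamine, pentamethylene-linked; 5 mol%), iPr2NEt (cat.), CH2Cl2, −78 °C; aq. NaHCO3
Reagents that add atoms: none
Why: In this Lewis-base-catalysed Mukaiyama aldol addition the chiral phosphoramide-bound trichlorosilyl cation activates only the conjugated aldehyde and shields its Si face, so the terminal carbon of the silyloxydiene adds to the Re face and sets C1 as (R), while the isopropenyl ketone needed later for regiospecific enol ether formation is installed intact.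

Step 5
Reactants: 7 prop-2-en-1-yl (2E,6E,8R)-8-hydroxy-3,7,11-trimethyl-10-oxododeca-2,6,11-trienoate
Product: 8 prop-2-en-1-yl (2E,6E,8R)-8-(tert-butyldimethylsilyloxy)-3,7,11-trimethyl-10-oxododeca-2,6,11-trienoate
Conditions: TBSOTf, 2,6-lutidine, CH2Cl2, −78 °C
Reagents that add atoms: tert-butyldimethylsilyl trifluoromethanesulfonate, CC(C)(C)[Si](C)(C)OS(=O)(=O)C(F)(F)F
Why: Silylation of the secondary allylic alcohol with the silyl triflate and a hindered pyridine base at low temperature should be faster than 6-endo oxa-Michael closure of the hydroxy enone and removes the retro-aldol pathway.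

Step 6
Reactants: 8 prop-2-en-1-yl (2E,6E,8R)-8-(tert-butyldimethylsilyloxy)-3,7,11-trimethyl-10-oxododeca-2,6,11-trienoate
Product: 9 (2E,6E,8R)-8-(tert-butyldimethylsilyloxy)-3,7,11-trimethyl-10-oxododeca-2,6,11-trienoic acid
Conditions: Pd(PPh3)4 (cat.), PPh3, potassium 2-ethylhexanoate, EtOAc/CH2Cl2, rt; aq. KHSO4
Reagents that add atoms: none
Why: Palladium-catalysed deallylation (π-allyl formation and allyl transfer to the carboxylate scavenger) frees the acid without amine nucleophiles that would add to the vinyl ketone and without hydroxide that would eliminate the β-silyloxy group.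

Step 7
Reactants: 9 (2E,6E,8R)-8-(tert-butyldimethylsilyloxy)-3,7,11-trimethyl-10-oxododeca-2,6,11-trienoic acid
Product: 12 (1R,5S,7S)-7-[(1R)-1-(tert-butyldimethylsilyloxy)-4-methyl-3-oxopent-4-en-1-yl]-7-methyl-2-methylidenebicyclo[3.1.1]heptan-6-one, via acid chloride 10 (not isolated), via vinylketene 11 (not isolated)
Conditions: 1-chloro-N,N,2-trimethylprop-1-en-1-amine, CH2Cl2, 0 °C to rt; then slow addition to Et3N, toluene, 110 °C (0.005 M)
Reagents that add atoms: none
Why: The acid chloride loses HCl from the γ-methyl group to give a vinylketene, which adds to the C6=C11 alkene in the intramolecular crossed ketene–alkene [2+2] cycloaddition established for geranoyl-type chlorides (carbonyl carbon to C6, ketene α-carbon to the more substituted C11), so the cyclobutanone and the six-membered ring form together; the addition is suprafacial on the (E)-alkene, which places the C11 methyl syn and the side chain anti to the three-carbon bridge, and the face is set by C1 through the rotamer with C1–H over the forming ring, the C2 branch anti to the incoming ketene and the silyloxy group outside, which should lead to the (1R,5S,7S) bicycle.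

Step 8
Reactants: 12 (1R,5S,7S)-7-[(1R)-1-(tert-butyldimethylsilyloxy)-4-methyl-3-oxopent-4-en-1-yl]-7-methyl-2-methylidenebicyclo[3.1.1]heptan-6-one
Product: 13 (1R,5S,7S)-7-[(1R)-1-(tert-butyldimethylsilyloxy)-4-methyl-3-(triethylsilyloxy)pent-3-en-1-yl]-7-methyl-2-methylidenebicyclo[3.1.1]heptan-6-one
Conditions: RhCl(PPh3)3 (cat.), Et3SiH, THF, 40 °C
Reagents that add atoms: triethylsilane, CC[SiH](CC)CC
Why: Rhodium-catalysed 1,4-hydrosilylation of the α-methylene ketone with a monohydrosilane puts hydrogen on the terminal CH2 and silicon on oxygen, so the tetrasubstituted C3=C4 enol ether is formed regiospecifically (no C2 enolisation, no β-elimination of the C1 silyloxy group), while the cyclobutanone and the 1,1-disubstituted alkene react much more slowly under these conditions.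

Step 9
Reactants: 13 (1R,5S,7S)-7-[(1R)-1-(tert-butyldimethylsilyloxy)-4-methyl-3-(triethylsilyloxy)pent-3-en-1-yl]-7-methyl-2-methylidenebicyclo[3.1.1]heptan-6-one
Product: 14 (1S,2S,6R,7S,8R)-6-(tert-butyldimethylsilyloxy)-2-hydroxy-3,3,7-trimethyl-9-methylidenetricyclo[5.4.0.0^2,8]undecan-4-one
Conditions: TiCl4, 2,6-di-tert-butyl-4-methylpyridine, CH2Cl2, −78 °C (0.01 M); aq. NaHCO3
Reagents that add atoms: none
Why: TiCl4 binds the strained C5 carbonyl and the tetrasubstituted triethylsilyl enol ether attacks it through C4, after which chloride takes the silyl group and aqueous work-up frees the tertiary carbinol. The closest known reaction type is the intramolecular Mukaiyama aldol addition of an enol silane to a ketone, here a cyclobutanone whose carbonyl strain favours addition and disfavours reversal. The seven-membered ring C11–C1–C2–C3–C4–C5–C6 closes in a 7-(enolendo)-exo-trig mode, and the tether forces an open transition state in which the C5–O bond lies anti to C3 about the forming C4–C5 bond, an arrangement that a Lewis acid-mediated enol silane addition can adopt and a chelated metal enolate cannot. The new stereocentre C5 is controlled by the bicycle: the side chain hangs from C11 on the face of the cyclobutane opposite the C7–C8–C9 bridge, so C4 can reach only that face of C5 and the hydroxyl must end up syn to the bridge. Regioselectivity (C4 and not C2) is secured by the defined enol ether, chemoselectivity by the absence of any other electrophile, and survival of the acid-labile methylenecyclobutane by low temperature, high dilution and the hindered pyridine that scavenges protons.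

Step 10
Reactants: 14 (1S,2S,6R,7S,8R)-6-(tert-butyldimethylsilyloxy)-2-hydroxy-3,3,7-trimethyl-9-methylidenetricyclo[5.4.0.0^2,8]undecan-4-one
Product: 15 (1S,2S,6R,7S,8R)-6-(tert-butyldimethylsilyloxy)-2-hydroxy-3,3,7,9-tetramethyltricyclo[5.4.0.0^2,8]undec-9-en-4-one
Conditions: Pd(dba)2 (cat.), P(tBu)3 (cat.), iPrCOCl (cat.), toluene, 80 °C
Reagents that add atoms: none
Why: Palladium hydride-catalysed alkene isomerisation (hydropalladation and β-hydride elimination) should move the exocyclic double bond to the more stable trisubstituted C8=C9 position, the only one available because C10 is a bridgehead, under neutral conditions that create neither a cation nor a free radical next to the cyclobutane; it is placed here so that no 1,1-disubstituted alkene is exposed to stannyl radicals in step 12.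

Step 11
Reactants: 15 (1S,2S,6R,7S,8R)-6-(tert-butyldimethylsilyloxy)-2-hydroxy-3,3,7,9-tetramethyltricyclo[5.4.0.0^2,8]undec-9-en-4-one
Product: 16 methyl (1S,2S,6R,7S,8R)-6-(tert-butyldimethylsilyloxy)-3,3,7,9-tetramethyl-4-oxotricyclo[5.4.0.0^2,8]undec-9-en-2-yl oxalate
Conditions: ClC(O)CO2Me, DMAP (cat.), pyridine, CH2Cl2, 0 °C to rt
Reagents that add atoms: methyl chlorooxoacetate, COC(=O)C(=O)Cl
Why: Acylation of the tertiary carbinol with the small, highly electrophilic methyl oxalyl chloride under nucleophilic catalysis gives the mixed oxalate for radical deoxygenation without ever forming the alkoxide, which could revert by retro-aldol cleavage.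

Step 12
Reactants: 16 methyl (1S,2S,6R,7S,8R)-6-(tert-butyldimethylsilyloxy)-3,3,7,9-tetramethyl-4-oxotricyclo[5.4.0.0^2,8]undec-9-en-2-yl oxalate
Product: 17 (1R,2R,6R,7S,8R)-6-(tert-butyldimethylsilyloxy)-3,3,7,9-tetramethyltricyclo[5.4.0.0^2,8]undec-9-en-4-one
Conditions: Bu3SnH, AIBN, toluene, 110 °C
Reagents that add atoms: none
Why: Barton–McCombie-type radical deoxygenation of a tertiary methyl oxalate: stannyl radical addition and fragmentation give the C5 cyclobutyl radical, which is held in the cage and can accept hydrogen only on the face syn to the three-carbon bridge (C4 stays anti), while a 1,2-acyl shift to the C3 ketone would need a more strained ring-contracted radical and should not compete at high stannane concentration.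

Step 13
Reactants: 17 (1R,2R,6R,7S,8R)-6-(tert-butyldimethylsilyloxy)-3,3,7,9-tetramethyltricyclo[5.4.0.0^2,8]undec-9-en-4-one
Product: 18 (1R,2S,6R,7R,8R)-6-(tert-butyldimethylsilyloxy)-3,3,7,9-tetramethyltricyclo[5.4.0.0^2,8]undec-9-ene-4,11-dione
Conditions: CrO3, 3,5-dimethylpyrazole, CH2Cl2, −20 °C
Reagents that add atoms: chromium trioxide, O=[Cr](=O)=O
Why: Allylic oxidation with the CrO3–3,5-dimethylpyrazole complex converts the ring methylene C7 next to the trisubstituted alkene into the conjugated ketone, the position oxidised in the α-pinene-to-verbenone transformation; the bridgehead C10–H cannot give a stabilised allylic intermediate, and the saturated ketone and silyl ether are inert.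

Step 14
Reactants: 18 (1R,2S,6R,7R,8R)-6-(tert-butyldimethylsilyloxy)-3,3,7,9-tetramethyltricyclo[5.4.0.0^2,8]undec-9-ene-4,11-dione
Product: 19 (1R,2S,6R,7R,8R)-6-hydroxy-3,3,7,9-tetramethyltricyclo[5.4.0.0^2,8]undec-9-ene-4,11-dione
Conditions: HF·pyridine, pyridine, THF, 0 °C to rt
Reagents that add atoms: none
Why: Desilylation with buffered hydrogen fluoride frees the hindered C1 carbinol under non-basic conditions, avoiding retro-aldol opening of the seven-membered β-hydroxy ketone.

Step 15
Reactants: 19 (1R,2S,6R,7R,8R)-6-hydroxy-3,3,7,9-tetramethyltricyclo[5.4.0.0^2,8]undec-9-ene-4,11-dione; 20 tiglic aldehyde [(2E)-2-methylbut-2-enal]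
Product: 21 (1R,2R,3R,5R,7S,8R)-5-hydroxy-2,6,6,11-tetramethyl-9-oxotricyclo[5.4.0.0^2,8]undec-10-en-3-yl (2E)-2-methylbut-2-enoate
Conditions: SmI2 (30 mol%, pre-mixed with the aldehyde), excess 20, THF, −10 °C
Reagents that add atoms: none
Why: Evans–Tishchenko reaction: the trivalent samarium alkoxide generated from SmI2 and the excess aldehyde (pre-mixed so that no SmI2 remains to reduce the C7 enone) promotes hemiacetal formation at the C1 hydroxyl and intramolecular hydride transfer to the C3 ketone through a six-membered chelate, so hydride arrives on the face bearing the C1 oxygen and the new C3 carbinol is trans (1,3-anti, 3R), with C1 leaving the step already as its tiglate.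

Step 16
Reactants: 21 (1R,2R,3R,5R,7S,8R)-5-hydroxy-2,6,6,11-tetramethyl-9-oxotricyclo[5.4.0.0^2,8]undec-10-en-3-yl (2E)-2-methylbut-2-enoate; 22 3-methylbut-2-enoyl chloride
Product: 23 (1R,2R,3R,5R,7S,8R)-2,6,6,11-tetramethyl-5-(3-methylbut-2-enoyloxy)-9-oxotricyclo[5.4.0.0^2,8]undec-10-en-3-yl (2E)-2-methylbut-2-enoate (CNP0277258.1)
Conditions: pyridine, DMAP (cat.), CH2Cl2, 0 °C to rt
Reagents that add atoms: none
Why: Esterification of the remaining hindered secondary alcohol through the N-acylpyridinium ion (acid chloride, pyridine, DMAP), using pyridine instead of a trialkylamine to limit vinylketene formation and deconjugation of the senecioyl group, gives the target.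

**Compound list**

1 | geranic acid, (2E)-3,7-dimethylocta-2,6-dienoic acid | CC(C)=CCC/C(C)=C/C(=O)O | starting material
2 | prop-2-en-1-yl (2E)-3,7-dimethylocta-2,6-dienoate | CC(C)=CCC/C(C)=C/C(=O)OCC=C | intermediate
3 | prop-2-en-1-yl (2E,6E)-8-hydroxy-3,7-dimethylocta-2,6-dienoate (formed in the flask) | OC/C(C)=C/CC/C(C)=C/C(=O)OCC=C | intermediate
4 | prop-2-en-1-yl (2E,6E)-3,7-dimethyl-8-oxoocta-2,6-dienoate | O=C/C(C)=C/CC/C(C)=C/C(=O)OCC=C | intermediate
5 | 3-methylbut-3-en-2-one | CC(=O)C(C)=C | starting material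
6 | 3-methyl-2-(trimethylsilyloxy)buta-1,3-diene | C=C(O[Si](C)(C)C)C(C)=C | intermediate
7 | prop-2-en-1-yl (2E,6E,8R)-8-hydroxy-3,7,11-trimethyl-10-oxododeca-2,6,11-trienoate | C=C(C)C(=O)C[C@@H](O)/C(C)=C/CC/C(C)=C/C(=O)OCC=C | intermediate
8 | prop-2-en-1-yl (2E,6E,8R)-8-(tert-butyldimethylsilyloxy)-3,7,11-trimethyl-10-oxododeca-2,6,11-trienoate | C=C(C)C(=O)C[C@@H](O[Si](C)(C)C(C)(C)C)/C(C)=C/CC/C(C)=C/C(=O)OCC=C | intermediate
9 | (2E,6E,8R)-8-(tert-butyldimethylsilyloxy)-3,7,11-trimethyl-10-oxododeca-2,6,11-trienoic acid | C=C(C)C(=O)C[C@@H](O[Si](C)(C)C(C)(C)C)/C(C)=C/CC/C(C)=C/C(=O)O | intermediate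
10 | (2E,6E,8R)-8-(tert-butyldimethylsilyloxy)-3,7,11-trimethyl-10-oxododeca-2,6,11-trienoyl chloride (formed in the flask) | C=C(C)C(=O)C[C@@H](O[Si](C)(C)C(C)(C)C)/C(C)=C/CC/C(C)=C/C(=O)Cl | intermediate
11 | (6E,8R)-8-(tert-butyldimethylsilyloxy)-7,11-dimethyl-3-methylidenedodeca-1,6,11-triene-1,10-dione, the vinylketene (formed in the flask) | C=C(C)C(=O)C[C@@H](O[Si](C)(C)C(C)(C)C)/C(C)=C/CCC(=C)C=C=O | intermediate
12 | (1R,5S,7S)-7-[(1R)-1-(tert-butyldimethylsilyloxy)-4-methyl-3-oxopent-4-en-1-yl]-7-methyl-2-methylidenebicyclo[3.1.1]heptan-6-one | C=C1CC[C@@H]2C(=O)[C@H]1[C@@]2(C)[C@H](O[Si](C)(C)C(C)(C)C)CC(=O)C(C)=C | intermediate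
13 | (1R,5S,7S)-7-[(1R)-1-(tert-butyldimethylsilyloxy)-4-methyl-3-(triethylsilyloxy)pent-3-en-1-yl]-7-methyl-2-methylidenebicyclo[3.1.1]heptan-6-one | C=C1CC[C@@H]2C(=O)[C@H]1[C@@]2(C)[C@H](O[Si](C)(C)C(C)(C)C)CC(O[Si](CC)(CC)CC)=C(C)C | intermediate
14 | (1S,2S,6R,7S,8R)-6-(tert-butyldimethylsilyloxy)-2-hydroxy-3,3,7-trimethyl-9-methylidenetricyclo[5.4.0.0^2,8]undecan-4-one | C=C1CC[C@@H]2[C@]3(O)[C@H]1[C@@]2(C)[C@H](O[Si](C)(C)C(C)(C)C)CC(=O)C3(C)C | intermediate
15 | (1S,2S,6R,7S,8R)-6-(tert-butyldimethylsilyloxy)-2-hydroxy-3,3,7,9-tetramethyltricyclo[5.4.0.0^2,8]undec-9-en-4-one | CC(C)(C)[Si](C)(C)O[C@@H]1CC(=O)C(C)(C)[C@]2(O)[C@H]3CC=C(C)[C@@H]2[C@]31C | intermediate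
16 | methyl (1S,2S,6R,7S,8R)-6-(tert-butyldimethylsilyloxy)-3,3,7,9-tetramethyl-4-oxotricyclo[5.4.0.0^2,8]undec-9-en-2-yl oxalate | CC(C)(C)[Si](C)(C)O[C@@H]1CC(=O)C(C)(C)[C@]2(OC(=O)C(=O)OC)[C@H]3CC=C(C)[C@@H]2[C@]31C | intermediate
17 | (1R,2R,6R,7S,8R)-6-(tert-butyldimethylsilyloxy)-3,3,7,9-tetramethyltricyclo[5.4.0.0^2,8]undec-9-en-4-one | CC(C)(C)[Si](C)(C)O[C@@H]1CC(=O)C(C)(C)[C@@H]2[C@H]3CC=C(C)[C@@H]2[C@]31C | intermediate
18 | (1R,2S,6R,7R,8R)-6-(tert-butyldimethylsilyloxy)-3,3,7,9-tetramethyltricyclo[5.4.0.0^2,8]undec-9-ene-4,11-dione | CC(C)(C)[Si](C)(C)O[C@@H]1CC(=O)C(C)(C)[C@@H]2[C@H]3C(=O)C=C(C)[C@@H]2[C@]31C | intermediate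
19 | (1R,2S,6R,7R,8R)-6-hydroxy-3,3,7,9-tetramethyltricyclo[5.4.0.0^2,8]undec-9-ene-4,11-dione | O[C@@H]1CC(=O)C(C)(C)[C@@H]2[C@H]3C(=O)C=C(C)[C@@H]2[C@]31C | intermediate
20 | tiglic aldehyde, (2E)-2-methylbut-2-enal | C/C=C(\C)C=O | starting material
21 | (1R,2R,3R,5R,7S,8R)-5-hydroxy-2,6,6,11-tetramethyl-9-oxotricyclo[5.4.0.0^2,8]undec-10-en-3-yl (2E)-2-methylbut-2-enoate | C/C=C(\C)C(=O)O[C@@H]1C[C@@H](O)C(C)(C)[C@@H]2[C@H]3C(=O)C=C(C)[C@@H]2[C@]31C | intermediate
22 | 3-methylbut-2-enoyl chloride | CC(C)=CC(=O)Cl | starting material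
23 | (1R,2R,3R,5R,7S,8R)-2,6,6,11-tetramethyl-5-(3-methylbut-2-enoyloxy)-9-oxotricyclo[5.4.0.0^2,8]undec-10-en-3-yl (2E)-2-methylbut-2-enoate, CNP0277258.1 | C/C=C(\C)C(=O)O[C@@H]1C[C@@H](OC(=O)C=C(C)C)C(C)(C)[C@@H]2[C@H]3C(=O)C=C(C)[C@@H]2[C@]31C | target

**Count and risks**

Total step count: 16. Longest linear sequence: 15 steps (geranic acid to the target through steps 1, 2 and 4–16; step 3 is a one-step side branch).

Steps most likely to fail:

1. Step 9 (ring closure). The Lewis acid may protonate or ionise the strained methylenecyclobutane, or strip the silyl group before the hindered C4–C5 bond forms, and the aldol may revert on work-up. Fallback: activation is moved from the acceptor to the donor. Compound 13 is treated with tris(dimethylamino)sulfonium difluorotrimethylsilicate in THF at −78 °C, which unmasks the naked tetrasubstituted enolate under acid-free conditions. Addition through the same open arrangement and protonation of the aldolate with acetic acid at low temperature would give 14 directly. The fallback sets out from 13 and returns at 14 and makes no new compound.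

2. Step 7 (ketene cycloaddition). Face selection by the C1 silyloxy centre may be weak or opposite, and the allylic oxygen lowers the nucleophilicity of the alkene, so ketene oligomerisation may compete. Fallback: the stereocentre is taken off the alkene and C1 is created after the bicycle exists.
   - Enal 4 is converted (HC(OMe)3, MeOH, pyridinium p-toluenesulfonate) into its dimethyl acetal, prop-2-en-1-yl (2E,6E)-8,8-dimethoxy-3,7-dimethylocta-2,6-dienoate F1.
   - Deallylation (Pd(PPh3)4, morpholine, THF) gives (2E,6E)-8,8-dimethoxy-3,7-dimethylocta-2,6-dienoic acid F2.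
   - Cyclisation under the conditions of step 7 gives racemic (1R,5S,7S)-7-(dimethoxymethyl)-7-methyl-2-methylidenebicyclo[3.1.1]heptan-6-one F3, for which no face selection arises.
   - Mild hydrolysis (pyridinium p-toluenesulfonate, wet acetone) gives racemic (1R,5S,7S)-7-methyl-2-methylidene-6-oxobicyclo[3.1.1]heptane-7-carbaldehyde F4.
   - A catalyst-controlled direct aldol addition of 5 (Et2Zn, the ProPhenol antipode that gives the (R)-carbinol, THF) converts the two enantiomers of F4 into two diastereomers. These are (1R,5S,7S)-7-[(1R)-1-hydroxy-4-methyl-3-oxopent-4-en-1-yl]-7-methyl-2-methylidenebicyclo[3.1.1]heptan-6-one F5 and its isomer with the mirror-image bicycle, (1S,5R,7R)-7-[(1R)-1-hydroxy-4-methyl-3-oxopent-4-en-1-yl]-7-methyl-2-methylidenebicyclo[3.1.1]heptan-6-one F6, which are separated by chromatography.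
   - Silylation of F5 (TBSOTf, 2,6-lutidine) gives 12.

   The fallback sets out from 4 and returns at 12.

3. Step 15 (Evans–Tishchenko). The conjugated, α-branched aldehyde may fail to form the hemiacetal at the hindered C1 carbinol or to pass its hydride to the neopentyl C3 ketone, leaving Tishchenko dimerisation of the aldehyde and reduction or coupling by low-valent samarium as the main processes. Fallback: the reduction is run with the smallest and most reactive aldehyde and the ester is exchanged afterwards.
   - Compound 19 with SmI2 (cat.) and acetaldehyde in THF at −10 °C should give (1R,2R,3R,5R,7S,8R)-5-hydroxy-2,6,6,11-tetramethyl-9-oxotricyclo[5.4.0.0^2,8]undec-10-en-3-yl acetate F7.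
   - Acylation with 22 (pyridine, DMAP) gives (1R,2R,3R,5R,7S,8R)-2,6,6,11-tetramethyl-5-(3-methylbut-2-enoyloxy)-9-oxotricyclo[5.4.0.0^2,8]undec-10-en-3-yl acetate F8.
   - Selective methanolysis of the acetate (K2CO3, MeOH, 0 °C), which should be much faster than cleavage of the β,β-disubstituted conjugated ester, gives (1R,2S,4R,6R,7R,8R)-6-hydroxy-3,3,7,9-tetramethyl-11-oxotricyclo[5.4.0.0^2,8]undec-9-en-4-yl 3-methylbut-2-enoate F9.
   - Acylation with (2E)-2-methylbut-2-enoyl chloride (pyridine, DMAP) gives 23.

   The fallback sets out from 19 and returns at 23.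

Further compounds
F0 | step 9 | none | none
F1 | step 7 | prop-2-en-1-yl (2E,6E)-8,8-dimethoxy-3,7-dimethylocta-2,6-dienoate | COC(OC)/C(C)=C/CC/C(C)=C/C(=O)OCC=C
F2 | step 7 | (2E,6E)-8,8-dimethoxy-3,7-dimethylocta-2,6-dienoic acid | COC(OC)/C(C)=C/CC/C(C)=C/C(=O)O
F3 | step 7 | racemic (1R,5S,7S)-7-(dimethoxymethyl)-7-methyl-2-methylidenebicyclo[3.1.1]heptan-6-one (one enantiomer drawn) | C=C1CC[C@@H]2C(=O)[C@H]1[C@@]2(C)C(OC)OC
F4 | step 7 | racemic (1R,5S,7S)-7-methyl-2-methylidene-6-oxobicyclo[3.1.1]heptane-7-carbaldehyde (one enantiomer drawn) | C=C1CC[C@@H]2C(=O)[C@H]1[C@@]2(C)C=O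
F5 | step 7 | (1R,5S,7S)-7-[(1R)-1-hydroxy-4-methyl-3-oxopent-4-en-1-yl]-7-methyl-2-methylidenebicyclo[3.1.1]heptan-6-one | C=C1CC[C@@H]2C(=O)[C@H]1[C@@]2(C)[C@H](O)CC(=O)C(C)=C
F6 | step 7 | (1S,5R,7R)-7-[(1R)-1-hydroxy-4-methyl-3-oxopent-4-en-1-yl]-7-methyl-2-methylidenebicyclo[3.1.1]heptan-6-one | C=C1CC[C@H]2C(=O)[C@@H]1[C@]2(C)[C@H](O)CC(=O)C(C)=C
F7 | step 15 | (1R,2R,3R,5R,7S,8R)-5-hydroxy-2,6,6,11-tetramethyl-9-oxotricyclo[5.4.0.0^2,8]undec-10-en-3-yl acetate | CC(=O)O[C@@H]1C[C@@H](O)C(C)(C)[C@@H]2[C@H]3C(=O)C=C(C)[C@@H]2[C@]31C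
F8 | step 15 | (1R,2R,3R,5R,7S,8R)-2,6,6,11-tetramethyl-5-(3-methylbut-2-enoyloxy)-9-oxotricyclo[5.4.0.0^2,8]undec-10-en-3-yl acetate | CC(=O)O[C@@H]1C[C@@H](OC(=O)C=C(C)C)C(C)(C)[C@@H]2[C@H]3C(=O)C=C(C)[C@@H]2[C@]31C
F9 | step 15 | (1R,2S,4R,6R,7R,8R)-6-hydroxy-3,3,7,9-tetramethyl-11-oxotricyclo[5.4.0.0^2,8]undec-9-en-4-yl 3-methylbut-2-enoate | O[C@@H]1C[C@@H](OC(=O)C=C(C)C)C(C)(C)[C@@H]2[C@H]3C(=O)C=C(C)[C@@H]2[C@]31C
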